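**Strategy.** Everything rests on cutting the bond between C2 of the pyran ring and C1' of the 4-hydroxy-3,5-dimethoxyphenyl ring. C2 sits between O1 and, at the flav-3-ene oxidation level, the C3=C4 bond conjugated with ring A, so loss of ethoxide from C2 gives a flat, aromatic 1-benzopyrylium ion (O1, C2, C3, C4, ring A) that the C7 methoxy group stabilises. A chiral tartramic acid with a lanthanide triflate then transfers the aryl group of a boronate to C2 of this achiral cation, joining both halves and setting C2 in one operation. The precursor is a racemic 2-ethoxy-2H-chromene made from a coumarin; the C3 hydroxyl follows by hydroboration anti to the new aryl group.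

Key step: step 8

Remark: 1, 4 and 10 are assumed to be catalogue compounds, and the absolute sense of induction of the chiral acid in step 8 is assumed to be selectable by the choice of its antipode.

**Step 1**
Reactants: 1 2-bromo-4,6-dimethoxybenzaldehyde
Product: 2 2-bromo-6-hydroxy-4-methoxybenzaldehyde
Conditions: BCl3 (1.2 equiv), CH2Cl2, −78 °C to 0 °C; aq. work-up
Reagents that add atoms: none
Why: BCl3 chelates the aldehyde oxygen and the ortho methoxy oxygen, so chloride should remove only the methyl group on O6 (chelation-controlled Lewis acid ether cleavage) and leave the para methoxy group and the C–Br bond untouched.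

**Step 2**
Reactants: 2 2-bromo-6-hydroxy-4-methoxybenzaldehyde
Product: 3 5-bromo-7-methoxy-2H-chromen-2-one
Conditions: Ph3P=CHCO2Et (1.3 equiv), N,N-diethylaniline, reflux
Reagents that add atoms: ethyl (triphenylphosphoranylidene)acetate, CCOC(=O)C=P(c1ccccc1)(c1ccccc1)c1ccccc1
Why: Wittig olefination with a stabilised ylide, thermal E/Z equilibration and lactonisation of the ortho phenol onto the ethyl ester should close the pyranone ring (classical salicylaldehyde-to-coumarin Wittig annulation).

**Step 3**
Reactants: 4 3-(benzyloxy)benzaldehyde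
Product: 5 1-(benzyloxy)-3-ethenylbenzene
Conditions: Ph3PCH3Br, KOtBu, THF, 0 °C to rt
Reagents that add atoms: methyltriphenylphosphonium bromide, C[P+](c1ccccc1)(c1ccccc1)c1ccccc1.[Br-]
Why: Wittig methylenation of an aromatic aldehyde with the non-stabilised ylide, to which the benzyl ether is inert.

**Step 4**
Reactants: 5 1-(benzyloxy)-3-ethenylbenzene; 3 5-bromo-7-methoxy-2H-chromen-2-one
Product: 7 5-{2-[3-(benzyloxy)phenyl]ethyl}-7-methoxy-2H-chromen-2-one, via B-alkyl-9-BBN borane 6 (not isolated)
Conditions: 9-BBN, THF, rt; then 3, PdCl2(dppf) (5 mol %), aq. K3PO4, DMF, 50 °C; mild acid work-up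
Reagents that add atoms: none
Why: Anti-Markovnikov hydroboration of the styrene by 9-BBN and B-alkyl Suzuki–Miyaura coupling with the aryl bromide should form the C5–CH2 bond, and the acid work-up re-closes any lactone opened by the phosphate base.

**Step 5**
Reactants: 7 5-{2-[3-(benzyloxy)phenyl]ethyl}-7-methoxy-2H-chromen-2-one
Product: 9 2-ethoxy-5-{2-[3-(benzyloxy)phenyl]ethyl}-7-methoxy-2H-chromene (racemic at C2), via lactol 8 (not isolated)
Conditions: DIBAL-H (1.1 equiv), CH2Cl2, −78 °C; Rochelle salt work-up; crude lactol, EtOH, PPTS (cat.), rt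
Reagents that add atoms: ethanol, CCO
Why: Low-temperature DIBAL-H half-reduction of the lactone should stop at the lactol, and acid-catalysed exchange of its hydroxyl for ethoxy through the stabilised benzopyrylium ion gives the mixed acetal (partial lactone reduction followed by acetalisation).

**Step 6**
Reactants: 10 4-bromo-2,6-dimethoxyphenol
Product: 11 2-(benzyloxy)-5-bromo-1,3-dimethoxybenzene
Conditions: BnBr, K2CO3, DMF, rt
Reagents that add atoms: benzyl bromide, BrCc1ccccc1
Why: Williamson ether synthesis on the phenoxide, which protects the phenol that would otherwise quench the organometallic and boron chemistry of steps 7 and 8.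

**Step 7**
Reactants: 11 2-(benzyloxy)-5-bromo-1,3-dimethoxybenzene
Product: 14 diethyl [4-(benzyloxy)-3,5-dimethoxyphenyl]boronate, via aryllithium 12 (not isolated), via lithium aryltriethoxyborate 13 (not isolated)
Conditions: n-BuLi, THF, −78 °C; B(OEt)3, −78 °C to rt; HCl in Et2O (1.0 equiv), 0 °C; filtration and concentration under argon
Reagents that add atoms: triethyl borate, CCOB(OCC)OCC
Why: Bromine–lithium exchange, capture of the aryllithium by the borate and anhydrous protonolysis of one ethoxide of the ate complex should release the neutral diethyl boronate (lithiation–borylation of an aryl bromide).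

**Step 8**
Reactants: 9 2-ethoxy-5-{2-[3-(benzyloxy)phenyl]ethyl}-7-methoxy-2H-chromene; 14 diethyl [4-(benzyloxy)-3,5-dimethoxyphenyl]boronate
Product: 16 (2S)-2-[4-(benzyloxy)-3,5-dimethoxyphenyl]-5-{2-[3-(benzyloxy)phenyl]ethyl}-7-methoxy-2H-chromene, via 1-benzopyrylium ion 15 (not isolated)
Conditions: 14 (1.5 equiv), (2S,3S)-4-(dibenzylamino)-2,3-dihydroxy-4-oxobutanoic acid (N,N-dibenzyl-D-tartramic acid, 10 mol %), Ce(OTf)4 (5 mol %), EtOAc, −20 °C
Reagents that add atoms: none
Why: The lanthanide triflate ionises either enantiomer of acetal 9 to the same planar, aromatic 1-benzopyrylium ion 15, while the tartramic acid exchanges with the ethoxy groups of 14 to give a chiral acyloxy dioxaborolane whose ethoxide-bound ate form transfers its aryl group from boron to C2 inside the ion pair. The closest known reaction type is the chiral Brønsted acid/Lewis acid catalysed enantioselective addition of aryl boronates to 2-ethoxy-2H-chromenes, a Petasis-type boron-to-carbon aryl transfer onto an oxocarbenium ion. No ring is closed: the pyran ring is carried in intact and only the C2–C1' bond forms. The new C2 stereocentre is controlled by the catalyst, which has to deliver the aryl group to the Re face of C2 (O1 > C3 > H) to give the (S)-flav-3-ene; the antipodal acid from L-tartaric acid is used if the sense of induction turns out opposite. The step needs C2 over C4 regioselectivity, which the substrate should secure through the high positive charge at C2 next to O1 and the shielding of C4 by the peri C5 phenethyl chain. It also needs the catalysed pathway to outrun racemic background arylation, which the low temperature and the low nucleophilicity of the uncomplexed diethyl boronate should secure.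

**Step 9**
Reactants: 16 (2S)-2-[4-(benzyloxy)-3,5-dimethoxyphenyl]-5-{2-[3-(benzyloxy)phenyl]ethyl}-7-methoxy-2H-chromene
Product: 18 (2R,3S)-2-[4-(benzyloxy)-3,5-dimethoxyphenyl]-5-{2-[3-(benzyloxy)phenyl]ethyl}-7-methoxychroman-3-ol, via C3 borane 17 (not isolated)
Conditions: BH3·THF, THF, 0 °C to rt; then aq. NaOH, H2O2, 0 °C
Reagents that add atoms: hydrogen peroxide, OO
Why: Hydroboration–oxidation of a flav-3-ene: borane should add syn across C3=C4 on the face anti to the C2 aryl group with boron at C3, because hydride goes to the C4 terminus that is benzylic to the oxygen-rich ring A and crowded by the C5 chain, and stereoretentive C–B oxidation then gives the 3S alcohol 2,3-trans to the aryl group, so C2 controls C3.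

**Step 10**
Reactants: 18 (2R,3S)-2-[4-(benzyloxy)-3,5-dimethoxyphenyl]-5-{2-[3-(benzyloxy)phenyl]ethyl}-7-methoxychroman-3-ol
Product: 19 (2R,3S)-2-(4-hydroxy-3,5-dimethoxyphenyl)-5-[2-(3-hydroxyphenyl)ethyl]-7-methoxychroman-3-ol
Conditions: H2 (1 atm), 10% Pd/C, EtOAc/MeOH, rt
Reagents that add atoms: none
Why: Catalytic hydrogenolysis of the two aryl benzyl ethers under neutral conditions, under which the cyclic C2–O1 ether, the secondary alcohol and both stereocentres are expected to survive.

**Compound list**

1 | 2-bromo-4,6-dimethoxybenzaldehyde | COc1cc(Br)c(C=O)c(OC)c1 | starting material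
2 | 2-bromo-6-hydroxy-4-methoxybenzaldehyde | COc1cc(O)c(C=O)c(Br)c1 | intermediate
3 | 5-bromo-7-methoxy-2H-chromen-2-one | COc1cc(Br)c2C=CC(=O)Oc2c1 | intermediate
4 | 3-(benzyloxy)benzaldehyde | O=Cc1cccc(OCc2ccccc2)c1 | starting material
5 | 1-(benzyloxy)-3-ethenylbenzene | C=Cc1cccc(OCc2ccccc2)c1 | intermediate
6 | 9-{2-[3-(benzyloxy)phenyl]ethyl}-9-borabicyclo[3.3.1]nonane | C(Cc1cccc(OCc2ccccc2)c1)B1C2CCCC1CCC2 | intermediate
7 | 5-{2-[3-(benzyloxy)phenyl]ethyl}-7-methoxy-2H-chromen-2-one | COc1cc(CCc2cccc(OCc3ccccc3)c2)c2C=CC(=O)Oc2c1 | intermediate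
8 | 5-{2-[3-(benzyloxy)phenyl]ethyl}-7-methoxy-2H-chromen-2-ol (lactol, racemic at C2) | COc1cc(CCc2cccc(OCc3ccccc3)c2)c2C=CC(O)Oc2c1 | intermediate
9 | 2-ethoxy-5-{2-[3-(benzyloxy)phenyl]ethyl}-7-methoxy-2H-chromene (racemic at C2) | CCOC1C=Cc2c(CCc3cccc(OCc4ccccc4)c3)cc(OC)cc2O1 | intermediate
10 | 4-bromo-2,6-dimethoxyphenol | COc1cc(Br)cc(OC)c1O | starting material
11 | 2-(benzyloxy)-5-bromo-1,3-dimethoxybenzene | COc1cc(Br)cc(OC)c1OCc1ccccc1 | intermediate
12 | [4-(benzyloxy)-3,5-dimethoxyphenyl]lithium | [Li]c1cc(OC)c(OCc2ccccc2)c(OC)c1 | intermediate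
13 | lithium [4-(benzyloxy)-3,5-dimethoxyphenyl]triethoxyborate | [Li+].CCO[B-](OCC)(OCC)c1cc(OC)c(OCc2ccccc2)c(OC)c1 | intermediate
14 | diethyl [4-(benzyloxy)-3,5-dimethoxyphenyl]boronate | CCOB(OCC)c1cc(OC)c(OCc2ccccc2)c(OC)c1 | intermediate
15 | 5-{2-[3-(benzyloxy)phenyl]ethyl}-7-methoxy-1-benzopyrylium ion (achiral, planar) | COc1cc(CCc2cccc(OCc3ccccc3)c2)c2ccc[o+]c2c1 | intermediate
16 | (2S)-2-[4-(benzyloxy)-3,5-dimethoxyphenyl]-5-{2-[3-(benzyloxy)phenyl]ethyl}-7-methoxy-2H-chromene | COc1cc(CCc2cccc(OCc3ccccc3)c2)c2c(c1)O[C@H](c1cc(OC)c(OCc3ccccc3)c(OC)c1)C=C2 | intermediate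
17 | C3 borane of 16, boron at C3 on the ring face opposite the C2 aryl group (2,3-trans) | COc1cc(CCc2cccc(OCc3ccccc3)c2)c2c(c1)O[C@H](c1cc(OC)c(OCc3ccccc3)c(OC)c1)[C@@H](B)C2 | intermediate
18 | (2R,3S)-2-[4-(benzyloxy)-3,5-dimethoxyphenyl]-5-{2-[3-(benzyloxy)phenyl]ethyl}-7-methoxychroman-3-ol (2,3-trans) | COc1cc(CCc2cccc(OCc3ccccc3)c2)c2c(c1)O[C@H](c1cc(OC)c(OCc3ccccc3)c(OC)c1)[C@@H](O)C2 | intermediate
19 | (2R,3S)-2-(4-hydroxy-3,5-dimethoxyphenyl)-5-[2-(3-hydroxyphenyl)ethyl]-7-methoxychroman-3-ol (2,3-trans) | COc1cc(CCc2cccc(O)c2)c2c(c1)O[C@H](c1cc(OC)c(O)c(OC)c1)[C@@H](O)C2 | target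

**Count**

Total step count: 10. Longest linear sequence: 7 steps (steps 1, 2, 4, 5, 8, 9, 10).

**Steps most likely to fail**

Step 8. A racemic background addition may compete with the catalysed aryl transfer, or the transfer from boron may be slow, so that enantiofacial control is poor or conversion stalls. The acid-sensitive flav-3-ene may also disproportionate on prolonged contact with the Lewis acid. The fallback sets out from bromide 11 and acetal 9. Magnesium insertion into 11 (Mg, THF) should give [4-(benzyloxy)-3,5-dimethoxyphenyl]magnesium bromide F1. This Grignard reagent displaces the ethoxy group of 9 (THF, 0 °C, classical substitution of 2-alkoxy-2H-chromenes through the benzopyrylium ion pair) and forms the same C2–aryl bond without stereocontrol. The product is the racemic flav-3-ene, that is 16 together with its mirror image, (2R)-2-[4-(benzyloxy)-3,5-dimethoxyphenyl]-5-{2-[3-(benzyloxy)phenyl]ethyl}-7-methoxy-2H-chromene F2. Preparative chiral SFC on a polysaccharide phase separates the two, and the route is rejoined at 16.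

Step 9. Boron may be delivered to C4 instead of C3 or to the face syn to the aryl group, and the C3 borane may undergo β-elimination of the O1 aryloxide with opening of the pyran ring before it is oxidised. The fallback sets out from 16. Dihydroxylation (OsO4 cat., NMO, acetone/H2O) anti to the C2 aryl group should give (2R,3S,4S)-2-[4-(benzyloxy)-3,5-dimethoxyphenyl]-5-{2-[3-(benzyloxy)phenyl]ethyl}-7-methoxychroman-3,4-diol F3, the 2,3-trans-3,4-cis diol. Ionic hydrogenation (Et3SiH, TFA, CH2Cl2, −20 °C) then removes only the C4 hydroxyl, whose benzylic cation is stabilised by O1 and the C7 methoxy group, and the route is rejoined at 18.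

Step 5. The lactol aluminate may be over-reduced, the lactol may open to the hydroxycinnamaldehyde and isomerise to the E form that cannot re-close, and the acetal may ionise on silica. The fallback sets out from coumarin 7. Deliberate full reduction with excess DIBAL-H (CH2Cl2, −78 °C to 0 °C) should give 2-[(1Z)-3-hydroxyprop-1-en-1-yl]-5-methoxy-3-{2-[3-(benzyloxy)phenyl]ethyl}phenol F4. MnO2 (CH2Cl2, rt) oxidises the allylic alcohol selectively to the Z-enal, which closes to lactol 8. Acetalisation with EtOH/PPTS as in step 5 rejoins the route at 9.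

**Further compounds**

F1 | step 8 | [4-(benzyloxy)-3,5-dimethoxyphenyl]magnesium bromide | COc1cc([Mg]Br)cc(OC)c1OCc1ccccc1
F2 | step 8 | (2R)-2-[4-(benzyloxy)-3,5-dimethoxyphenyl]-5-{2-[3-(benzyloxy)phenyl]ethyl}-7-methoxy-2H-chromene | COc1cc(CCc2cccc(OCc3ccccc3)c2)c2c(c1)O[C@@H](c1cc(OC)c(OCc3ccccc3)c(OC)c1)C=C2
F3 | step 9 | (2R,3S,4S)-2-[4-(benzyloxy)-3,5-dimethoxyphenyl]-5-{2-[3-(benzyloxy)phenyl]ethyl}-7-methoxychroman-3,4-diol | COc1cc(CCc2cccc(OCc3ccccc3)c2)c2c(c1)O[C@H](c1cc(OC)c(OCc3ccccc3)c(OC)c1)[C@@H](O)[C@H]2O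
F4 | step 5 | 2-[(1Z)-3-hydroxyprop-1-en-1-yl]-5-methoxy-3-{2-[3-(benzyloxy)phenyl]ethyl}phenol | COc1cc(O)c(/C=C\CO)c(CCc2cccc(OCc3ccccc3)c2)c1
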